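**Assumptions (one line each)**
- The target's C7 is (7R) by CIP; this is the natural-series configuration. The sparteine enantiomer used with Cu/O2 is chosen to deliver it.
- Bestmann–Ohira reagent, Ghosez's reagent, PMBCl and methyl orsellinate are bought, not made.

## Retrosynthetic overview
1. Target ⇒ C7 orsellinate ester (bis-PMB protected) of the tertiary 7-OH azaphilone, with the acrylic acid held as a t-Bu ester. A single TFA step removes the PMB ethers and the t-Bu ester.
2. The C7 quaternary (R) stereocentre comes from Cu/sparteine/O2 hydroxylative dearomatization of a pyrano-quinone methide (the last ring-forming event, the carbocycle).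
3. The pyran ring (O2–C1/C3) forms first, by Ag(I) 6-endo cycloisomerization of an o-alkynyl salicylaldehyde. The alkyne comes from Sonogashira coupling of an aryl iodide with t-Bu (E)-pent-2-en-4-ynoate.
4. The aryl iodide is made from 2,6-dimethoxytoluene by Vilsmeier formylation, directed ortho-iodination and selective ortho-demethylation.

## Forward route

**Step 1**
Reactants: 1 (1,3-dimethoxy-2-methylbenzene), 2 (DMF)
Product: 3 (2,4-dimethoxy-3-methylbenzaldehyde)
Conditions: POCl3, DMF, 0 → 70 °C; aq. NaOAc workup
Reagents that add atoms: DMF, CN(C)C=O (supplies the CHO)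
Why: Vilsmeier–Haack formylation occurs at C4, para to one OMe and ortho to the other, the only activated position that is not flanked on both sides; no stereocentre is formed.

**Step 2**
Reactants: 3, 4 (iodine)
Product: 5 (6-iodo-2,4-dimethoxy-3-methylbenzaldehyde)
Conditions: (a) Me2NCH2CH2NHMe, n-BuLi, THF, –20 °C, then 3, then n-BuLi (3 equiv), –20 → 0 °C; (b) I2, THF, –78 °C → rt; aq. workup
Reagents that add atoms: I2, II
Why: Comins α-amino-alkoxide-directed ortho-lithiation occurs at C6, the only free position ortho to the masked CHO, and I2 traps it. This places the halide at the carbon that becomes C4a.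

**Step 3**
Reactants: 5
Product: 6 (2-hydroxy-6-iodo-4-methoxy-3-methylbenzaldehyde)
Conditions: BCl3 (1.1 equiv), CH2Cl2, –78 → 0 °C; aq. NaHCO3
Reagents that add atoms: none
Why: Chelation-controlled Lewis-acid O-demethylation cleaves only the OMe ortho to the aldehyde. This unmasks the future C8 oxygen as a chelated phenol and leaves the C6 oxygen as OMe.

**Step 4**
Reactants: 7 (tert-butyl (E)-4-oxobut-2-enoate), 8 (Bestmann–Ohira reagent)
Product: 9 (tert-butyl (E)-pent-2-en-4-ynoate)
Conditions: K2CO3, MeOH, THF, 0 °C → rt
Reagents that add atoms: dimethyl (1-diazo-2-oxopropyl)phosphonate, CC(=O)C(=[N+]=[N-])P(=O)(OC)OC (supplies the terminal alkyne carbon)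
Why: Ohira–Bestmann homologation of an aldehyde to a terminal alkyne under mild base; the E-enoate and the t-Bu ester survive.

**Step 5**
Reactants: 6, 9
Product: 10 (tert-butyl (2E)-5-(2-formyl-3-hydroxy-5-methoxy-4-methylphenyl)pent-2-en-4-ynoate)
Conditions: PdCl2(PPh3)2 (5 mol %), CuI (10 mol %), Et3N, THF, rt
Reagents that add atoms: none
Why: Sonogashira coupling of the aryl iodide with the terminal enyne; the free chelated phenol and the aldehyde are tolerated.

**Step 6**
Reactants: 10
Product: 11 (tert-butyl (2E)-3-(6-methoxy-7-methyl-8-oxo-8H-isochromen-3-yl)acrylate, the neutral pyrylium-phenolate, i.e. pyrano-quinone-methide, form)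
Conditions: AgOTf (5 mol %), 2,6-di-tert-butylpyridine (5 mol %), CH2Cl2, rt
Reagents that add atoms: none
Why: Ag(I)-catalysed 6-endo-dig attack of the aldehyde oxygen on the alkyne gives the 2-benzopyrylium, and loss of the phenolic proton gives neutral 11 (an isomer of 10). The pyran ring is formed here, and no stereocentre arises. The hindered base protects the t-Bu ester from traces of TfOH, and the conjugating acrylate could in principle favour 5-exo closure, so the 6-endo selectivity is monitored.

**Step 7**
Reactants: 11
Product: 12 (tert-butyl (E)-3-[(7R)-7-hydroxy-7-methyl-6,8-dioxo-7,8-dihydro-6H-isochromen-3-yl]acrylate)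
Conditions: CuCl2 (1.1 equiv), sparteine (1.2 equiv, the enantiomer that delivers 7R), O2 (1 atm), CH2Cl2, –20 → 0 °C; then PPh3 (1.5 equiv), 30 min; sat. aq. NH4Cl workup; recrystallize to upgrade ee
Reagents that add atoms: O2, O=O; water, O (hydrolysis of the C6 oxocarbenium, losing MeOH)
Why: Enantioselective hydroxylative dearomatization: the electron-rich enol-ether carbon C7 is oxygenated by O2 within the chiral Cu(II)–sparteine complex, which sets the C7 quaternary stereocentre (R). PPh3 reduces the hydroperoxide to the alcohol, and aqueous workup converts the 6-OMe oxocarbenium to the 6-ketone, giving the 6,8-dione.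

**Step 8**
Reactants: 13 (methyl orsellinate), 14 (PMBCl)
Product: 15 (methyl 2,4-bis[(4-methoxybenzyl)oxy]-6-methylbenzoate)
Conditions: PMBCl (2.5 equiv), K2CO3, TBAI (cat.), DMF, 60 °C
Reagents that add atoms: 4-methoxybenzyl chloride, ClCc1ccc(OC)cc1 (the PMB groups)
Why: Williamson O-alkylation of both phenols, giving protecting groups that TFA removes later together with the t-Bu ester.

**Step 9**
Reactants: 15
Product: 16 (2,4-bis[(4-methoxybenzyl)oxy]-6-methylbenzoic acid)
Conditions: KOH, ethylene glycol/H2O, 120 °C; then 1 M HCl to pH 3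
Reagents that add atoms: water, O
Why: Forcing saponification is needed for the di-ortho-substituted benzoate, and the PMB ethers are base-stable.

**Step 10**
Reactants: 16, 17 (Ghosez reagent)
Product: 18 (2,4-bis[(4-methoxybenzyl)oxy]-6-methylbenzoyl chloride)
Conditions: 17 (1.2 equiv), CH2Cl2, 0 °C → rt, 1 h; concentrate and use directly
Reagents that add atoms: 1-chloro-N,N,2-trimethylprop-1-enylamine, CC(C)=C(Cl)N(C)C (supplies Cl)
Why: Neutral conversion of the acid to the acid chloride avoids HCl-mediated loss of the PMB ethers.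

**Step 11**
Reactants: 12, 18
Product: 19 (tert-butyl (E)-3-[(7R)-7-{[2,4-bis(PMBO)-6-methylbenzoyl]oxy}-7-methyl-6,8-dioxo-7,8-dihydro-6H-isochromen-3-yl]acrylate)
Conditions: DMAP (1.5 equiv), pyridine (10 equiv), CH2Cl2 or DCE, 40 °C, 16–24 h
Reagents that add atoms: none beyond 18
Why: Nucleophilic acyl substitution at the tertiary alcohol; the C–O bond at C7 is not broken and C7 has no α-H, so configuration is retained. Tertiary amines do not form vinylogous pyridones with the azaphilone, unlike primary amines.

**Step 12**
Reactants: 19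
Product: 20 (mitorubrinic acid)
Conditions: TFA/CH2Cl2 (1:4), anisole (10 equiv), 0 °C → rt, 1–2 h
Reagents that add atoms: none
Why: Acidolysis removes both PMB ethers (the cations are trapped by anisole) and the t-Bu ester in one step. The azaphilone, the C7 ester and the E-olefin are acid-stable, and no stereocentre is touched.

## Compound list
1 | 1,3-dimethoxy-2-methylbenzene | COc1cccc(OC)c1C | starting material
2 | N,N-dimethylformamide | CN(C)C=O | starting material
3 | 2,4-dimethoxy-3-methylbenzaldehyde | O=Cc1ccc(OC)c(C)c1OC | intermediate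
4 | iodine | II | starting material
5 | 6-iodo-2,4-dimethoxy-3-methylbenzaldehyde | O=Cc1c(I)cc(OC)c(C)c1OC | intermediate
6 | 2-hydroxy-6-iodo-4-methoxy-3-methylbenzaldehyde | O=Cc1c(I)cc(OC)c(C)c1O | intermediate
7 | tert-butyl (E)-4-oxobut-2-enoate | O=C/C=C/C(=O)OC(C)(C)C | starting material
8 | dimethyl (1-diazo-2-oxopropyl)phosphonate | CC(=O)C(=[N+]=[N-])P(=O)(OC)OC | starting material
9 | tert-butyl (E)-pent-2-en-4-ynoate | C#C/C=C/C(=O)OC(C)(C)C | intermediate
10 | tert-butyl (2E)-5-(2-formyl-3-hydroxy-5-methoxy-4-methylphenyl)pent-2-en-4-ynoate | O=Cc1c(C#C/C=C/C(=O)OC(C)(C)C)cc(OC)c(C)c1O | intermediate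
11 | tert-butyl (2E)-3-(6-methoxy-7-methyl-8-oxo-8H-isochromen-3-yl)acrylate | COC1=C(C)C(=O)C2=COC(/C=C/C(=O)OC(C)(C)C)=CC2=C1 | intermediate
12 | tert-butyl (E)-3-[(7R)-7-hydroxy-7-methyl-6,8-dioxo-7,8-dihydro-6H-isochromen-3-yl]acrylate | O[C@]1(C)C(=O)C=C2C=C(/C=C/C(=O)OC(C)(C)C)OC=C2C1=O | intermediate
13 | methyl 2,4-dihydroxy-6-methylbenzoate (methyl orsellinate) | COC(=O)c1c(C)cc(O)cc1O | starting material
14 | 4-methoxybenzyl chloride | ClCc1ccc(OC)cc1 | starting material
15 | methyl 2,4-bis[(4-methoxybenzyl)oxy]-6-methylbenzoate | COC(=O)c1c(C)cc(OCc2ccc(OC)cc2)cc1OCc1ccc(OC)cc1 | intermediate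
16 | 2,4-bis[(4-methoxybenzyl)oxy]-6-methylbenzoic acid | Cc1cc(OCc2ccc(OC)cc2)cc(OCc2ccc(OC)cc2)c1C(=O)O | intermediate
17 | 1-chloro-N,N,2-trimethylprop-1-en-1-amine (Ghosez reagent) | CC(C)=C(Cl)N(C)C | starting material
18 | 2,4-bis[(4-methoxybenzyl)oxy]-6-methylbenzoyl chloride | Cc1cc(OCc2ccc(OC)cc2)cc(OCc2ccc(OC)cc2)c1C(=O)Cl | intermediate
19 | protected ester (t-Bu acrylate, bis-PMB orsellinate) | Cc1cc(OCc2ccc(OC)cc2)cc(OCc2ccc(OC)cc2)c1C(=O)O[C@]1(C)C(=O)C=C2C=C(/C=C/C(=O)OC(C)(C)C)OC=C2C1=O | intermediate
20 | mitorubrinic acid | Cc1cc(O)cc(O)c1C(=O)O[C@]1(C)C(=O)C=C2C=C(/C=C/C(=O)O)OC=C2C1=O | target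

## Totals
- Total steps: 12.
- Longest linear sequence: 8 (Steps 1, 2, 3, 5, 6, 7, 11, 12).

## Three steps most likely to fail
1. **Step 2, Comins ortho-iodination.** Lithiation at C5, ortho to the 4-OMe, could compete with lithiation at C6 next to the aminoalkoxide.
   - Fallback (different approach): use 2,4-dimethoxy-3-methylbenzoic acid and do carboxylate-directed Pd(II) ortho-C–H iodination. Then reduce the acid to the benzyl alcohol and reoxidize to the aldehyde (LiAlH4, then MnO2) to rejoin the route at compound 5.
2. **Step 7, Cu/sparteine hydroxylation.** The 6-OMe pyranoquinone-methide is an unprecedented substrate for this chemistry, and ee and hydrolysis to the dione may be poor.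
   - Fallback (different approach): do a racemic hydroxylative dearomatization of 11 with PIFA in aqueous MeCN, then resolve the tert-butyl ester 12 by preparative chiral-phase SFC to give the (7R) enantiomer.
3. **Step 11, acylation.** The tertiary alcohol between two carbonyls and the di-ortho-substituted acid chloride make this a very hindered coupling.
   - Fallback (different approach): install the ester during dearomatization instead. Oxidize quinoid 11 with PIDA in the presence of acid 16 (acyloxylative dearomatization) to give racemic 19, then resolve it by chiral SFC and continue with Step 12.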